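**Retrosynthetic overview**
- The target comes from its 7,4'-bis-allyl ether by neutral Pd(0) deallylation.
- Key disconnection, C3–C4: a SmI2 ketyl-radical pinacol cyclisation of an aryl-aldehyde/α-aryloxy-aldehyde pair closes the pyran ring and sets C3 and C4 from C2.
- The dialdehyde comes from periodate cleavage of a 1,2-diol, made by benzylic SN2 opening (inversion, giving C2 = R) of a (2S,3S)-aryl glycidol by a salicylaldehyde phenol.
- The salicylaldehyde comes from anisole (double C–H borylation/oxidation, C-prenylation, formylation, O-allylation); the glycidol from 4-iodophenol and acrolein (Heck, O-allylation, organocatalytic epoxidation).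
- Ring order: rings A and B are bought as benzenes; the heterocycle is the only ring built, last, in the radical step.

Assumption: paraformaldehyde is counted as its monomer formaldehyde (6); allyl ethers are protecting groups (prenyl = 3-methylbut-2-en-1-yl, allyl = prop-2-en-1-yl).

**Step 1**
Reactants: 1 anisole
Product: 3 5-methoxybenzene-1,3-diol, via bis-boronate 2 (not isolated)
Conditions: [Ir(OMe)(cod)]2 (1.5 mol%), dtbpy (3 mol%), HBpin (3 equiv), THF, 80 °C; volatiles off; then Oxone, acetone/H2O, rt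
Reagents that add atoms: pinacolborane, B1OC(C)(C)C(C)(C)O1 (boryl groups of 2); potassium peroxymonosulfate (Oxone), [K+].[O-]S(=O)(=O)OO (the two new O atoms of 3)
Why: Sterically controlled Ir-catalysed C–H borylation (anisole reacts mainly meta, and the meta-boronate is borylated again only at the mutually meta C–H) followed by one-pot C–B oxidation; the minor para-boronate stops at the mono stage and is removed as 4-methoxyphenol.

**Step 2**
Reactants: 3 5-methoxybenzene-1,3-diol; 4 prenol (3-methylbut-2-en-1-ol)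
Product: 5 5-methoxy-2-prenylbenzene-1,3-diol
Conditions: acidic Al2O3 (Brockmann I), prenol (1.2 equiv), 1,2-dichloroethane, reflux
Reagents that add atoms: none
Why: Alumina-templated Friedel–Crafts allylation, in which both surface-bound phenolic OH groups direct the activated allylic alcohol to the carbon between them, as in the alumina synthesis of cannabigerol from olivetol.

**Step 3**
Reactants: 5 5-methoxy-2-prenylbenzene-1,3-diol; 6 formaldehyde (as paraformaldehyde)
Product: 7 2,4-dihydroxy-6-methoxy-3-prenylbenzaldehyde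
Conditions: MgCl2 (3 equiv), Et3N (6 equiv), (CH2O)n (4 equiv), MeCN, reflux; cold 10% citric acid work-up
Reagents that add atoms: none
Why: Casnati–Skattebøl ortho-formylation through the magnesium phenoxide; the two free ring positions of symmetric 5 are equivalent, so only one aldehyde can form, and the chelated product resists a second formylation.

**Step 4**
Reactants: 7 2,4-dihydroxy-6-methoxy-3-prenylbenzaldehyde
Product: 8 4-(allyloxy)-2-hydroxy-6-methoxy-3-prenylbenzaldehyde
Conditions: allyl bromide (1.05 equiv), K2CO3 (1.1 equiv), acetone, 50 °C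
Reagents that add atoms: allyl bromide, C=CCBr
Why: Williamson etherification selective for the more acidic, non-chelated 4-OH, because the 2-OH is held in a hydrogen bond to the formyl group.

**Step 5**
Reactants: 9 4-iodophenol; 10 acrolein
Product: 12 (E)-3-[4-(allyloxy)phenyl]prop-2-enal, via 4-hydroxycinnamaldehyde 11 (not isolated)
Conditions: Pd(OAc)2 (2 mol%), NaHCO3 (2.5 equiv), n-Bu4NCl (1 equiv), DMF, 40 °C; then K2CO3 (1.5 equiv), allyl bromide (1.3 equiv), 50 °C
Reagents that add atoms: allyl bromide, C=CCBr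
Why: Ligand-free Mizoroki–Heck arylation of acrolein (Jeffery conditions; syn-β-hydride elimination gives the E-enal), then Williamson O-allylation in the same pot once the aryl iodide is consumed.

**Step 6**
Reactants: 12 (E)-3-[4-(allyloxy)phenyl]prop-2-enal
Product: 14 [(2S,3S)-3-[4-(allyloxy)phenyl]oxiran-2-yl]methanol, via epoxy aldehyde 13 (not isolated)
Conditions: (R)-2-[bis(3,5-bis(trifluoromethyl)phenyl)(trimethylsilyloxy)methyl]pyrrolidine (10 mol%), 35% aq. H2O2 (1.3 equiv), CH2Cl2, rt; then MeOH, NaBH4, 0 °C; Et3N-deactivated silica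
Reagents that add atoms: hydrogen peroxide, OO
Why: Jørgensen iminium–enamine epoxidation, in which hydroperoxide adds to the β-carbon of the E-iminium ion on the face away from the Ar2C(OTMS) group and the enamine closes to the trans-epoxide (both epoxide centres set by the catalyst), followed by 1,2-reduction; the non-Lewis-acidic conditions tolerate the acid-sensitive p-alkoxyphenyl epoxide and the allyl ether. The catalyst enantiomer is assigned from this facial model, not from a recalled literature correlation, so the sign of rotation of 14 should be checked against (2S,3S)-3-arylglycidols before going on.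

**Step 7**
Reactants: 8 4-(allyloxy)-2-hydroxy-6-methoxy-3-prenylbenzaldehyde; 14 [(2S,3S)-3-[4-(allyloxy)phenyl]oxiran-2-yl]methanol
Product: 15 4-(allyloxy)-2-{[(1R,2S)-1-[4-(allyloxy)phenyl]-2,3-dihydroxypropyl]oxy}-6-methoxy-3-prenylbenzaldehyde
Conditions: 8 (1.3 equiv), Cs2CO3 (0.3 equiv), DMF, 4 Å MS, 65 °C
Reagents that add atoms: none
Why: Phenoxide SN2 opening of the aryl glycidol at the benzylic carbon (activated by the p-alkoxyphenyl group, as in the reboxetine phenoxide/phenylglycidol opening) with inversion, which sets the future C2 as R; excess phenol keeps the alkoxide protonated and suppresses Payne rearrangement.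

**Step 8**
Reactants: 15 diol ether
Product: 16 4-(allyloxy)-2-{[(1R)-1-[4-(allyloxy)phenyl]-2-oxoethyl]oxy}-6-methoxy-3-prenylbenzaldehyde
Conditions: NaIO4 (1.5 equiv), THF/pH 7 phosphate buffer, 0 °C, 20 min; extract, dry, use at once without chromatography
Reagents that add atoms: none
Why: Malaprade glycol cleavage frees the configurationally labile α-aryloxy-α-aryl aldehyde under neutral conditions that leave the prenyl and allyl alkenes untouched; C2 is not involved.

**Step 9**
Reactants: 16 dialdehyde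
Product: 17 (2R,3S,4S)-7-(allyloxy)-2-[4-(allyloxy)phenyl]-5-methoxy-8-prenyl-3,4-dihydro-2H-chromene-3,4-diol
Conditions: SmI2 (2.5 equiv, 0.1 M in THF), t-BuOH (2 equiv), −78 °C, slow addition of 16 to the SmI2 solution; sat. aq. NH4Cl
Reagents that add atoms: none
Why: SmI2 pinacol cyclisation, in which the aryl ketyl radical adds to the samarium-bound aliphatic formyl group inside a chelate that holds both oxygens cis, with the C2 aryl group pseudo-equatorial and the new C3–O bond anti to O1 (the cis-diol, anti-to-α-oxygen outcome known for α-alkoxy 1,6-dialdehydes); this forms C3–C4, closes the pyran ring and sets C3 (S) and C4 (S) as the 2,3-trans-3,4-cis diol.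

**Step 10**
Reactants: 17 bis-allyl ether
Product: 18 (2R,3S,4S)-2-(4-hydroxyphenyl)-5-methoxy-8-prenyl-3,4-dihydro-2H-chromene-3,4,7-triol (5-O-methyl-8-prenylafzelechin-4β-ol)
Conditions: Pd(PPh3)4 (5 mol%), morpholine (6 equiv), degassed THF, rt
Reagents that add atoms: none
Why: Tsuji–Trost deallylation under neutral conditions that spare the prenyl group and the acid-labile p-hydroxybenzylic 4-OH; no stereocentre is touched.

**Compound list**
1 | anisole | COc1ccccc1 | starting material
2 | 2,2'-(5-methoxy-1,3-phenylene)bis(4,4,5,5-tetramethyl-1,3,2-dioxaborolane) | COc1cc(B2OC(C)(C)C(C)(C)O2)cc(B2OC(C)(C)C(C)(C)O2)c1 | intermediate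
3 | 5-methoxybenzene-1,3-diol | COc1cc(O)cc(O)c1 | intermediate
4 | prenol (3-methylbut-2-en-1-ol) | CC(C)=CCO | starting material
5 | 5-methoxy-2-(3-methylbut-2-en-1-yl)benzene-1,3-diol | COc1cc(O)c(CC=C(C)C)c(O)c1 | intermediate
6 | formaldehyde (paraformaldehyde) | C=O | starting material
7 | 2,4-dihydroxy-6-methoxy-3-(3-methylbut-2-en-1-yl)benzaldehyde | COc1cc(O)c(CC=C(C)C)c(O)c1C=O | intermediate
8 | 2-hydroxy-6-methoxy-3-(3-methylbut-2-en-1-yl)-4-(prop-2-en-1-yloxy)benzaldehyde | COc1cc(OCC=C)c(CC=C(C)C)c(O)c1C=O | intermediate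
9 | 4-iodophenol | Oc1ccc(I)cc1 | starting material
10 | acrolein | C=CC=O | starting material
11 | (E)-3-(4-hydroxyphenyl)prop-2-enal | O=C/C=C/c1ccc(O)cc1 | intermediate
12 | (E)-3-[4-(prop-2-en-1-yloxy)phenyl]prop-2-enal | O=C/C=C/c1ccc(OCC=C)cc1 | intermediate
13 | (2R,3S)-3-[4-(prop-2-en-1-yloxy)phenyl]oxirane-2-carbaldehyde | O=C[C@@H]1O[C@H]1c1ccc(OCC=C)cc1 | intermediate
14 | [(2S,3S)-3-[4-(prop-2-en-1-yloxy)phenyl]oxiran-2-yl]methanol | OC[C@@H]1O[C@H]1c1ccc(OCC=C)cc1 | intermediate
15 | 2-{[(1R,2S)-2,3-dihydroxy-1-[4-(prop-2-en-1-yloxy)phenyl]propyl]oxy}-6-methoxy-3-(3-methylbut-2-en-1-yl)-4-(prop-2-en-1-yloxy)benzaldehyde | COc1cc(OCC=C)c(CC=C(C)C)c(O[C@H](c2ccc(OCC=C)cc2)[C@@H](O)CO)c1C=O | intermediate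
16 | 6-methoxy-3-(3-methylbut-2-en-1-yl)-2-{[(1R)-2-oxo-1-[4-(prop-2-en-1-yloxy)phenyl]ethyl]oxy}-4-(prop-2-en-1-yloxy)benzaldehyde | COc1cc(OCC=C)c(CC=C(C)C)c(O[C@H](c2ccc(OCC=C)cc2)C=O)c1C=O | intermediate
17 | (2R,3S,4S)-5-methoxy-8-(3-methylbut-2-en-1-yl)-7-(prop-2-en-1-yloxy)-2-[4-(prop-2-en-1-yloxy)phenyl]-3,4-dihydro-2H-chromene-3,4-diol | COc1cc(OCC=C)c(CC=C(C)C)c2c1[C@H](O)[C@H](O)[C@@H](c1ccc(OCC=C)cc1)O2 | intermediate
18 | (2R,3S,4S)-2-(4-hydroxyphenyl)-5-methoxy-8-(3-methylbut-2-en-1-yl)-3,4-dihydro-2H-chromene-3,4,7-triol | COc1cc(O)c(CC=C(C)C)c2c1[C@H](O)[C@H](O)[C@@H](c1ccc(O)cc1)O2 | target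

**Step count:** 10 steps in total (steps 1, 5 and 6 are one-pot, two-stage operations). Longest linear sequence: 8 steps (steps 1–4, then 7–10).

**Steps most likely to fail, with fallbacks**

Step 2 (regioselective C-prenylation between the two hydroxyls; C4/C6 alkylation, over-alkylation or chroman formation may compete). The fallback sets out from 3 and comes back at 5, replacing templated electrophilic substitution by directed ortho-metalation. Compound 3 is protected with MOMCl/i-Pr2NEt as 1-methoxy-3,5-bis(methoxymethoxy)benzene F1. Lithiation with n-BuLi (THF, 0 °C) occurs between the two MOM ethers, and quenching with prenyl bromide gives 5-methoxy-1,3-bis(methoxymethoxy)-2-(3-methylbut-2-en-1-yl)benzene F2. Mild acetal cleavage (cat. HCl, MeOH, rt) returns 5.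

Step 7 (SN2 by a hindered, hydrogen-bonded, weakly nucleophilic phenoxide; risks are low conversion, attack at the non-benzylic carbon, or SN1 erosion at the benzylic centre). The fallback sets out from 8 and 9 and comes back at 16, making the C2–O1 bond by carbenoid O–H insertion instead of substitution.
- Compound 9 is cross-coupled with ethyl diazoacetate (Pd(PPh3)4, Ag2CO3, Et3N, toluene, rt) to give ethyl 2-diazo-2-(4-hydroxyphenyl)acetate F3.
- O-Allylation (allyl bromide, K2CO3) gives ethyl 2-diazo-2-[4-(prop-2-en-1-yloxy)phenyl]acetate F4.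
- Enantioselective O–H insertion into the 2-OH of 8 (Cu(I) or Pd(II) with a chiral spiro-bisoxazoline, or Rh2(OAc)4 with a chiral phosphoric acid) gives the (R)-α-aryloxy ester, ethyl (2R)-2-[6-formyl-5-methoxy-2-(3-methylbut-2-en-1-yl)-3-(prop-2-en-1-yloxy)phenoxy]-2-[4-(prop-2-en-1-yloxy)phenyl]acetate F5.
- DIBAL reduces the ester and the formyl group to (2R)-2-[6-(hydroxymethyl)-5-methoxy-2-(3-methylbut-2-en-1-yl)-3-(prop-2-en-1-yloxy)phenoxy]-2-[4-(prop-2-en-1-yloxy)phenyl]ethanol F6.
- Buffered Dess–Martin oxidation of both alcohols gives 16, used at once in step 9.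

Step 9 (the key cyclisation; risks are epimerisation of 16 at C2, reductive loss of the α-aryloxy group, or the wrong C4 configuration). The fallback sets out from 16 and comes back at 17, replacing kinetic chelate control by stereoconvergent oxidation/reduction at C4. If the cyclisation gives the 3,4-trans isomer (2R,3S,4R)-5-methoxy-8-(3-methylbut-2-en-1-yl)-7-(prop-2-en-1-yloxy)-2-[4-(prop-2-en-1-yloxy)phenyl]-3,4-dihydro-2H-chromene-3,4-diol F7, alone or mixed with 17, the crude diol is oxidised at the benzylic carbinol with MnO2 (CH2Cl2, rt). This gives the dihydroflavonol (2R,3R)-3-hydroxy-5-methoxy-8-(3-methylbut-2-en-1-yl)-7-(prop-2-en-1-yloxy)-2-[4-(prop-2-en-1-yloxy)phenyl]-2,3-dihydro-4H-chromen-4-one F8. L-Selectride (THF, −78 °C) then delivers hydride from the equatorial side to give the axial 4-OH cis to the 3-OH, which is 17.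

**Further compounds**
F1 | step 2 | 1-methoxy-3,5-bis(methoxymethoxy)benzene | COCOc1cc(OC)cc(OCOC)c1
F2 | step 2 | 5-methoxy-1,3-bis(methoxymethoxy)-2-(3-methylbut-2-en-1-yl)benzene | COCOc1cc(OC)cc(OCOC)c1CC=C(C)C
F3 | step 7 | ethyl 2-diazo-2-(4-hydroxyphenyl)acetate | CCOC(=O)C(=[N+]=[N-])c1ccc(O)cc1
F4 | step 7 | ethyl 2-diazo-2-[4-(prop-2-en-1-yloxy)phenyl]acetate | CCOC(=O)C(=[N+]=[N-])c1ccc(OCC=C)cc1
F5 | step 7 | ethyl (2R)-2-[6-formyl-5-methoxy-2-(3-methylbut-2-en-1-yl)-3-(prop-2-en-1-yloxy)phenoxy]-2-[4-(prop-2-en-1-yloxy)phenyl]acetate | COc1cc(OCC=C)c(CC=C(C)C)c(O[C@H](c2ccc(OCC=C)cc2)C(=O)OCC)c1C=O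
F6 | step 7 | (2R)-2-[6-(hydroxymethyl)-5-methoxy-2-(3-methylbut-2-en-1-yl)-3-(prop-2-en-1-yloxy)phenoxy]-2-[4-(prop-2-en-1-yloxy)phenyl]ethanol | COc1cc(OCC=C)c(CC=C(C)C)c(O[C@H](c2ccc(OCC=C)cc2)CO)c1CO
F7 | step 9 | (2R,3S,4R)-5-methoxy-8-(3-methylbut-2-en-1-yl)-7-(prop-2-en-1-yloxy)-2-[4-(prop-2-en-1-yloxy)phenyl]-3,4-dihydro-2H-chromene-3,4-diol | COc1cc(OCC=C)c(CC=C(C)C)c2c1[C@@H](O)[C@H](O)[C@@H](c1ccc(OCC=C)cc1)O2
F8 | step 9 | (2R,3R)-3-hydroxy-5-methoxy-8-(3-methylbut-2-en-1-yl)-7-(prop-2-en-1-yloxy)-2-[4-(prop-2-en-1-yloxy)phenyl]-2,3-dihydro-4H-chromen-4-one | COc1cc(OCC=C)c(CC=C(C)C)c2c1C(=O)[C@H](O)[C@@H](c1ccc(OCC=C)cc1)O2
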